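The numbers in the tables were generated by integration with made-up constants; noise was put on by code.

The pitfall in a curve that goes flat is to ask when it stopped. If the plateau is a balance, forward rate over back rate is one there, time drops out of the ratio, and you can reckon where it stops.

common to all: free catalyst 1.2 mol%

| flask | starting material | partner | impurity | temperature | remark | time |
|---|---|---|---|---|---|---|
| grey | 5 mM (fed, over 30 s) | 1.2 equiv | 2.5 µM | 20 °C | run made earlier |  |
| ochre | 5 mM (fed, over 30 s) | 1.2 equiv | 3.9 µM | 31 °C | run made earlier |  |
| violet | 5 mM (fed, over 30 s) | 1.2 equiv | 7.4 µM | 20 °C | run made earlier |  |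
| alpha | 5.0 mM (fed, over 30 s) | 1.20 equiv | 6.5 µM | 25 °C |  | 12 min |
| gamma | 5.0 mM | 1.20 equiv | 2.0 µM | 25 °C | everything together at the start | 12 min |

| run | time / min | target / % | starting material / % |
|---|---|---|---|
| grey | 0.833 | 38 | 53 |
| grey | 2.00 | 59 | 30 |
| grey | 4.00 | 71 | 20 |
| grey | 6.00 | 76 | 18 |
| grey | 8.00 | 77 | 17 |
| ochre | 1.50 | 63 | 24 |
| ochre | 3.00 | 68 | 16 |
| ochre | 5.00 | 70 | 14 |
| ochre | 6.00 | 68 | 14 |
| ochre | 8.00 | 65 | 19 |
| violet | 0.667 | 30 | 67 |
| violet | 1.33 | 48 | 39 |
| violet | 2.50 | 62 | 26 |
| violet | 4.00 | 69 | 21 |
| violet | 8.00 | 74 | 13 |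

(each reading ± 2 percentage points)

- the winner by amount of target, in percent of the starting material charged; "neither" if no more than 2 percentage points parts them (alpha / gamma / neither)
- how much target is there at the end, in percent of the starting material charged: alpha
- how much target is there at the end, in percent of the starting material charged: gamma

- a reading or a percentage of target counts all its forms, free or not

You asked for a quick number, and your forecast has gamma ahead, with 72% for alpha and 75% for gamma, on the ground that “Gamma's lower impurity gives it a slight edge”.

My own reckoning goes by the plateau. Let a be the fraction of the starting material charge left, and d the excess of partner in equivalents. I take it that each starting material consumed takes one partner, so the partner left, in equivalents on that charge, is b = a + d. From the last readings, at 8.00 min: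

S = a·b: grey 0.0629, ochre 0.0741, violet 0.0429; mean 0.0600

Each a carries a scatter of 2 percentage points, and the runs lie at 20 °C and 31 °C, either side of the 25 °C of alpha and gamma, so I hold the mean as one value read from these runs, the stall product: fraction left times equivalents left once the curve is flat. Neither feed nor impurity stands in it, so I give alpha and gamma one plateau, and both get 12 min, while grey was already flat by 6.00 min:

a = (√(d·d + 4S) − d)/2 = 16.5%

target = 1 − a − missing share = 1 − 16.5% − 11.7% = 71.9%

The missing share is the mean gap in the balance at 8.00 min. So I say neither, each near 71.9%, which matches your alpha and stands below your gamma.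

The flask gives neither: alpha 72.1%, gamma 72.2%, inside the margin of 2 points.

    starting material + partner ⇌ target (K = 59.0 L mol⁻¹, k = 5.10 L mol⁻¹ s⁻¹, Ea = 52.0 kJ mol⁻¹, ΔH = −15.0 kJ mol⁻¹)
    starting material + partner ⇌ isomer of the product (K = 360 L mol⁻¹, k = 0.690 L mol⁻¹ s⁻¹, Ea = 39.0 kJ mol⁻¹, ΔH = 16.0 kJ mol⁻¹)
    target + free catalyst ⇌ isomer of the product + free catalyst, rate k3*[free catalyst]*[target] forward; the back reaction follows from the equilibrium constant (k = 220 L mol⁻¹ s⁻¹, Ea = 38.0 kJ mol⁻¹)
    free catalyst + impurity → spent catalyst A (k = 27000 L mol⁻¹ s⁻¹, Ea = 17.0 kJ mol⁻¹)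
    crystals ⇌ target, rate k5*(cs5 - [target]) while solid is left; crystals form when [target] > cs5 (solubility = 0.0890 mM, k = 1.10 s⁻¹)
    2 free catalyst → spent catalyst B (k = 84.0 L mol⁻¹ s⁻¹, Ea = 36.0 kJ mol⁻¹)
    (constants at 25 °C)

At 12.0 min gamma holds 17% of its starting material and 30% of its partner charge, so S = 0.0607; alpha, with 17% and 30%, gives 0.0607. Now take the neighbouring flask, gamma with 3.00 equiv of partner. There d = 2.00, and the stall product 0.0600 puts a at 2.95%. That flask ends with 3.0% of its starting material and 68% of its partner, so S = 0.0612, and with target at 85.6%.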